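**Plan**

1. Retrosynthesis (labdane numbering): remove the formate and the silyl ether, then cut C9–C10 of ring B. This leads back to a ring A lactone in which the 4β-carboxyl (C19) is tied to C10, and whose C5 side chain ends in a (Z)-allylsilane C8(CH2SiMe3)=C9.
2. Enabling feature: on ring A the C19 carboxyl at C4 and the C10 position are 1,3-cis-diaxial, so a 19→10 γ-lactone masks both the acid and a tertiary C10 cation. The C8(17) methylene is the scar of the allylsilane terminator.
3. Further cuts: C8–C17 and C7–C8 (two successive cross-couplings on a 1,1-dibromoalkene), C5–C6 (radical addition to an iodolactone), C10–CH3 and C4–CH3 (methyl coupling and conjugate addition).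
4. Forward order: ring A lactone from methyl 3-oxocyclohex-1-ene-1-carboxylate (steps 1–5), side chain from (S)-citronellol (steps 6–8), union (steps 9–10), ring B closed last (step 11), then deprotection and formylation.
5. Stereochemistry: C4 from catalyst-controlled conjugate addition; C10–O and C5–I from anti iodolactonisation; C5 from radical trapping on the lactone face; C13 from (S)-citronellol; alkene geometry from trans-selective coupling then retention; C9 and C10 in the key step.

Key step: step 11

Assumption: the ligand enantiomer in step 1 is taken to be the one that delivers the (S)-configured quaternary centre, by analogy with related β-ester cyclohexenones.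
Remark: labdane locants (C1–C20) are used for the atoms of all intermediates; α/β refer to the final decalin faces.

**Step 1**
Reactants: 1 methyl 3-oxocyclohex-1-ene-1-carboxylate
Product: 3 methyl (S)-1-methyl-3-(trifluoromethylsulfonyloxy)cyclohex-2-ene-1-carboxylate, via methylzinc enolate 2 (not isolated)
Conditions: Me2Zn (3 equiv), (CuOTf)2·C6H6 (2.5 mol %), chiral sulfonate-bearing NHC ligand (5 mol %, from its imidazolinium salt), Et2O, −30 °C; then Tf2O, −78 to 0 °C
Reagents that add atoms: dimethylzinc C[Zn]C; triflic anhydride O=S(=O)(OS(=O)(=O)C(F)(F)F)C(F)(F)F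
Why: Copper-catalysed asymmetric conjugate addition places methyl on the ester-bearing β-carbon (C4) under ligand control, and O-triflation of the regiodefined zinc enolate fixes the C5=C10 double bond.

**Step 2**
Reactants: 3 methyl (S)-1-methyl-3-(trifluoromethylsulfonyloxy)cyclohex-2-ene-1-carboxylate
Product: 4 methyl (S)-1,3-dimethylcyclohex-2-ene-1-carboxylate
Conditions: MeMgBr (1.3 equiv), Fe(acac)3 (5 mol %), THF/NMP, −30 °C
Reagents that add atoms: methylmagnesium bromide C[Mg]Br
Why: Iron-catalysed Kumada-type coupling of the enol triflate should be much faster than Grignard attack on the hindered α-quaternary ester, and it installs the C10 methyl without moving the double bond.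

**Step 3**
Reactants: 4 methyl (S)-1,3-dimethylcyclohex-2-ene-1-carboxylate
Product: 6 (S)-1,3-dimethylcyclohex-2-ene-1-carboxylic acid, via lithium carboxylate 5 (not isolated)
Conditions: LiOH, THF/MeOH/H2O, 60 °C; then aq. HCl to pH 2
Reagents that add atoms: lithium hydroxide [Li+].[OH-]
Why: Ester saponification; the α-carbon is quaternary, so neither epimerisation nor conjugation of the alkene is possible.

**Step 4**
Reactants: 6 (S)-1,3-dimethylcyclohex-2-ene-1-carboxylic acid
Product: 7 (1R,5R,8R)-8-iodo-1,5-dimethyl-6-oxabicyclo[3.2.1]octan-7-one (19→10 lactone, iodine on C5 anti to the lactone bridge)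
Conditions: I2, NaHCO3, MeCN/H2O, 0 °C to rt, dark
Reagents that add atoms: iodine II
Why: Iodolactonisation: the C19 carboxylate opens the iodonium ion at the tertiary carbon C10 (Markovnikov) in an anti addition, so the lactone oxygen is necessarily cis-bridged (β) and the iodine on C5 is α.

**Step 5**
Reactants: 7 (1R,5R,8R)-8-iodo-1,5-dimethyl-6-oxabicyclo[3.2.1]octan-7-one
Product: 8 2-{2-[(1S,5R,8S)-1,5-dimethyl-7-oxo-6-oxabicyclo[3.2.1]octan-8-yl]ethyl}-4,4,5,5-tetramethyl-1,3,2-dioxaborolane (C6–C7 chain on C5 syn to the lactone bridge, H-5 α)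
Conditions: vinylboronic acid pinacol ester (5 equiv), Bu3SnH (1.3 equiv, slow addition), AIBN (0.2 equiv), benzene, 80 °C
Reagents that add atoms: vinylboronic acid pinacol ester C=CB1OC(C)(C)C(C)(C)O1
Why: Tin-mediated Giese addition of the C5 radical to the vinylboronate (α-boryl radical stabilisation); the planar radical should be trapped on the face of the hydrogen-free two-atom lactone bridge and not under the carbocycle, where the axial H-1 and H-3 stand, which places the chain equatorial (β).

**Step 6**
Reactants: 9 (S)-citronellol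
Product: 10 tert-butyl{[(3S)-3,7-dimethyloct-6-en-1-yl]oxy}dimethylsilane
Conditions: TBSCl, imidazole, DMF, rt
Reagents that add atoms: tert-butyldimethylsilyl chloride CC(C)(C)[Si](C)(C)Cl
Why: Standard silylation of the primary alcohol; the C13 stereocentre comes unchanged from the chiral pool.

**Step 7**
Reactants: 10 tert-butyl{[(3S)-3,7-dimethyloct-6-en-1-yl]oxy}dimethylsilane
Product: 12 (4S)-6-(tert-butyldimethylsilyloxy)-4-methylhexanal, via ozonide 11 (not isolated)
Conditions: O3, CH2Cl2, −78 °C; then PPh3, −78 °C to rt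
Reagents that add atoms: ozone [O-][O+]=O
Why: Ozonolysis of the trisubstituted alkene with reductive work-up gives the C9 aldehyde; the remote stereocentre is untouched.

**Step 8**
Reactants: 12 (4S)-6-(tert-butyldimethylsilyloxy)-4-methylhexanal
Product: 13 tert-butyl{[(3S)-7,7-dibromo-3-methylhept-6-en-1-yl]oxy}dimethylsilane
Conditions: CBr4, PPh3, Zn dust, CH2Cl2, 0 °C to rt
Reagents that add atoms: carbon tetrabromide BrC(Br)(Br)Br
Why: Corey–Fuchs dibromo-olefination (first stage) adds C8; zinc keeps the mixture free of Ph3PBr2, which could attack the silyl ether.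

**Step 9**
Reactants: 8 2-{2-[(1S,5R,8S)-1,5-dimethyl-7-oxo-6-oxabicyclo[3.2.1]octan-8-yl]ethyl}-4,4,5,5-tetramethyl-1,3,2-dioxaborolane; 13 tert-butyl{[(3S)-7,7-dibromo-3-methylhept-6-en-1-yl]oxy}dimethylsilane
Product: 14 (1S,5R,8S)-8-[(3Z,7S)-3-bromo-9-(tert-butyldimethylsilyloxy)-7-methylnon-3-en-1-yl]-1,5-dimethyl-6-oxabicyclo[3.2.1]octan-7-one
Conditions: PdCl2(dppf) (5 mol %), Cs2CO3 (3 equiv), THF/H2O (10:1), 60 °C; aq. NH4Cl work-up (re-closes any opened lactone)
Reagents that add atoms: none
Why: B-alkyl Suzuki–Miyaura coupling; oxidative addition should occur at the less hindered C–Br bond trans to the alkyl chain, so C7 ends trans to C11 and the remaining bromine cis (Z).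

**Step 10**
Reactants: 14 (1S,5R,8S)-8-[(3Z,7S)-3-bromo-9-(tert-butyldimethylsilyloxy)-7-methylnon-3-en-1-yl]-1,5-dimethyl-6-oxabicyclo[3.2.1]octan-7-one
Product: 15 (1S,5R,8S)-8-{(3Z,7S)-9-(tert-butyldimethylsilyloxy)-7-methyl-3-[(trimethylsilyl)methyl]non-3-en-1-yl}-1,5-dimethyl-6-oxabicyclo[3.2.1]octan-7-one
Conditions: Me3SiCH2MgCl, ZnCl2, THF, 0 °C; then 14, Pd(P(t-Bu)3)2 (3 mol %), THF, 40 °C
Reagents that add atoms: (trimethylsilylmethyl)magnesium chloride C[Si](C)(C)C[Mg]Cl
Why: Negishi coupling of the alkenyl bromide with retention of configuration gives the (Z)-allylsilane (CH2SiMe3 cis to C11); the organozinc reagent leaves the lactone alone.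

**Step 11**
Reactants: 15 (1S,5R,8S)-8-{(3Z,7S)-9-(tert-butyldimethylsilyloxy)-7-methyl-3-[(trimethylsilyl)methyl]non-3-en-1-yl}-1,5-dimethyl-6-oxabicyclo[3.2.1]octan-7-one
Product: 17 (13S)-15-(tert-butyldimethylsilyloxy)labd-8(17)-en-19-oic acid, via trimethylsilyl ester 16 (not isolated)
Conditions: TMSOTf (0.2 equiv), 2,6-di-tert-butyl-4-methylpyridine (0.2 equiv), CH2Cl2, −78 to −20 °C; then aq. citric acid (pH 4), rt
Reagents that add atoms: none
Why: Proposed new method: O-silylation of the lactone carbonyl by TMSOTf should ionise the tertiary C10–O bond to a 1-methylcyclohexyl cation that carries the C19 silyl ester; the allylsilane attacks through C9 (SE2'), and loss of Me3Si+ from the β-silyl cation at C8 gives the 8(17)-methylene and returns TMSOTf, so the step is a net silyl-transfer isomerisation and the work-up frees the acid. The closest known reaction types are the Lewis-acid alkylation of arenes and allylsilanes by tertiary alkyl esters, lactones and halides (Friedel–Crafts and Hosomi–Sakurai tert-alkylation) and allylsilane-terminated cation–olefin cyclisation. Ring B closes in a 6-endo-trig mode with respect to the C8=C9 bond. C10 is set with inversion: the departing carboxylate stays 1,3-diaxial over the β-lobe, so C9 bonds to the outward α-lobe along the equatorial direction from the equatorial C5 chain, which gives the trans-decalin with the methyl pushed β-axial; C9 is set by the (Z)-allylsilane geometry in a chair transition state, which places C11 equatorial (H-9 α). The step needs ionisation and C–C bond formation to outrun protodesilylation and E1 loss from C10; this should be secured by the high nucleophilicity of the trisubstituted allylsilane held five atoms from C10, by the harmless return of the ion pair to the lactone, and by the hindered pyridine, which traps adventitious TfOH without deprotonating the cation.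

**Step 12**
Reactants: 17 (13S)-15-(tert-butyldimethylsilyloxy)labd-8(17)-en-19-oic acid
Product: 18 (13S)-15-hydroxylabd-8(17)-en-19-oic acid (imbricatolic acid)
Conditions: HF·pyridine, pyridine/THF, 0 °C to rt
Reagents that add atoms: none
Why: Buffered fluoride desilylation of the primary silyl ether; the conditions are too mild to isomerise the exocyclic alkene.

**Step 13**
Reactants: 18 (13S)-15-hydroxylabd-8(17)-en-19-oic acid
Product: 19 (13S)-15-formyloxylabd-8(17)-en-19-oic acid (target)
Conditions: N-formylbenzotriazole (1.5 equiv), THF, rt; aqueous work-up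
Reagents that add atoms: N-formylbenzotriazole O=Cn1nnc2ccccc12
Why: O-formylation of the primary alcohol by an N-acylazole under neutral conditions; the hindered tertiary carboxylic acid does not react durably, since any mixed anhydride is hydrolysed on work-up.

**Compound list**

1 | methyl 3-oxocyclohex-1-ene-1-carboxylate | COC(=O)C1=CC(=O)CCC1 | starting material
2 | methylzinc enolate (C5=C10) of methyl (S)-1-methyl-3-oxocyclohexane-1-carboxylate | COC(=O)[C@@]1(C)CCCC(O[Zn]C)=C1 | intermediate
3 | methyl (S)-1-methyl-3-(trifluoromethylsulfonyloxy)cyclohex-2-ene-1-carboxylate | COC(=O)[C@@]1(C)CCCC(OS(=O)(=O)C(F)(F)F)=C1 | intermediate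
4 | methyl (S)-1,3-dimethylcyclohex-2-ene-1-carboxylate | COC(=O)[C@@]1(C)CCCC(C)=C1 | intermediate
5 | lithium (S)-1,3-dimethylcyclohex-2-ene-1-carboxylate | [Li+].[O-]C(=O)[C@@]1(C)CCCC(C)=C1 | intermediate
6 | (S)-1,3-dimethylcyclohex-2-ene-1-carboxylic acid | OC(=O)[C@@]1(C)CCCC(C)=C1 | intermediate
7 | (1R,5R,8R)-8-iodo-1,5-dimethyl-6-oxabicyclo[3.2.1]octan-7-one | O=C1O[C@]2(C)CCC[C@@]1(C)[C@H]2I | intermediate
8 | 2-{2-[(1S,5R,8S)-1,5-dimethyl-7-oxo-6-oxabicyclo[3.2.1]octan-8-yl]ethyl}-4,4,5,5-tetramethyl-1,3,2-dioxaborolane | O=C1O[C@]2(C)CCC[C@@]1(C)[C@@H]2CCB3OC(C)(C)C(C)(C)O3 | intermediate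
9 | (S)-citronellol | CC(C)=CCC[C@H](C)CCO | starting material
10 | tert-butyl{[(3S)-3,7-dimethyloct-6-en-1-yl]oxy}dimethylsilane | CC(C)=CCC[C@H](C)CCO[Si](C)(C)C(C)(C)C | intermediate
11 | 3-[(3S)-5-(tert-butyldimethylsilyloxy)-3-methylpentyl]-5,5-dimethyl-1,2,4-trioxolane (ozonide, mixture at the ring CH) | CC1(C)OOC(CC[C@H](C)CCO[Si](C)(C)C(C)(C)C)O1 | intermediate
12 | (4S)-6-(tert-butyldimethylsilyloxy)-4-methylhexanal | O=CCC[C@H](C)CCO[Si](C)(C)C(C)(C)C | intermediate
13 | tert-butyl{[(3S)-7,7-dibromo-3-methylhept-6-en-1-yl]oxy}dimethylsilane | BrC(Br)=CCC[C@H](C)CCO[Si](C)(C)C(C)(C)C | intermediate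
14 | (1S,5R,8S)-8-[(3Z,7S)-3-bromo-9-(tert-butyldimethylsilyloxy)-7-methylnon-3-en-1-yl]-1,5-dimethyl-6-oxabicyclo[3.2.1]octan-7-one | O=C1O[C@]2(C)CCC[C@@]1(C)[C@@H]2CC/C(Br)=C/CC[C@H](C)CCO[Si](C)(C)C(C)(C)C | intermediate
15 | (1S,5R,8S)-8-{(3Z,7S)-9-(tert-butyldimethylsilyloxy)-7-methyl-3-[(trimethylsilyl)methyl]non-3-en-1-yl}-1,5-dimethyl-6-oxabicyclo[3.2.1]octan-7-one | O=C1O[C@]2(C)CCC[C@@]1(C)[C@@H]2CC/C(C[Si](C)(C)C)=C/CC[C@H](C)CCO[Si](C)(C)C(C)(C)C | intermediate
16 | trimethylsilyl (13S)-15-(tert-butyldimethylsilyloxy)labd-8(17)-en-19-oate | C=C1CC[C@@H]2[C@](C)(CCC[C@]2(C)C(=O)O[Si](C)(C)C)[C@H]1CC[C@H](C)CCO[Si](C)(C)C(C)(C)C | intermediate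
17 | (13S)-15-(tert-butyldimethylsilyloxy)labd-8(17)-en-19-oic acid | C=C1CC[C@@H]2[C@](C)(CCC[C@]2(C)C(=O)O)[C@H]1CC[C@H](C)CCO[Si](C)(C)C(C)(C)C | intermediate
18 | (13S)-15-hydroxylabd-8(17)-en-19-oic acid (imbricatolic acid) | C=C1CC[C@@H]2[C@](C)(CCC[C@]2(C)C(=O)O)[C@H]1CC[C@H](C)CCO | intermediate
19 | (13S)-15-formyloxylabd-8(17)-en-19-oic acid | C=C1CC[C@@H]2[C@](C)(CCC[C@]2(C)C(=O)O)[C@H]1CC[C@H](C)CCOC=O | target

**Step count and risks**

Total steps: 13. Longest linear sequence: 10 (steps 1–5 and 9–13).

Steps most likely to fail: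

1. Step 11 (carries the proposed new method). Ionisation of the tertiary lactone may be slower than protodesilylation of the allylsilane, or the C10 cation may lose a proton instead of being captured. The fallback sets out from 15 and comes back at 17, and generates the cation in the established way from a tertiary alcohol. 15 is reduced with LiAlH4 (THF, 0 °C) to the 19,10-diol F1. The primary hydroxyl is acetylated (Ac2O, pyridine) to the 19-monoacetate F2. F2 is cyclised with SnCl4 (CH2Cl2, −78 °C), an allylsilane-terminated cyclisation started by ionisation of the tertiary alcohol, to (13S)-19-acetoxy-15-(tert-butyldimethylsilyloxy)labd-8(17)-ene F3. Methanolysis (K2CO3, MeOH) gives the 19-alcohol F4, Dess–Martin oxidation gives the 19-aldehyde F5, and Pinnick oxidation (NaClO2, NaH2PO4, 2-methyl-2-butene) returns 17.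

2. Step 5. Facial selectivity in the trapping of the C5 radical may be poor or reversed (attack under the carbocycle would give the C5 epimer), and the radical may be reduced by the tin hydride before it adds.

3. Step 9. Transmetalation of the primary alkyl pinacol boronate may be slow, which would allow loss of trans-selectivity, double coupling or base-induced dehydrobromination of the dibromoalkene. The fallback sets out from 8 and comes back at 14, and changes the nucleophile from boron to zinc. Oxidation of 8 (NaBO3·4H2O, THF/H2O) gives the primary alcohol F6, and iodination (I2, PPh3, imidazole) gives the iodide F7. Zinc insertion (Zn, LiCl, THF) gives the alkylzinc iodide F8, which is coupled with 13 in a trans-selective Negishi monoalkylation (PdCl2(DPEphos), THF, 0 °C to rt) to give 14.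

**Further compounds**

F1 | step 11 | 19,10-diol from reduction of 15 (ring A with C19 CH2OH and tertiary C10 OH, allylsilane chain on C5) | OC[C@@]1(C)CCC[C@@](C)(O)[C@H]1CC/C(C[Si](C)(C)C)=C/CC[C@H](C)CCO[Si](C)(C)C(C)(C)C
F2 | step 11 | 19-monoacetate of F1 | CC(=O)OC[C@@]1(C)CCC[C@@](C)(O)[C@H]1CC/C(C[Si](C)(C)C)=C/CC[C@H](C)CCO[Si](C)(C)C(C)(C)C
F3 | step 11 | (13S)-19-acetoxy-15-(tert-butyldimethylsilyloxy)labd-8(17)-ene | C=C1CC[C@@H]2[C@](C)(CCC[C@]2(C)COC(C)=O)[C@H]1CC[C@H](C)CCO[Si](C)(C)C(C)(C)C
F4 | step 11 | (13S)-15-(tert-butyldimethylsilyloxy)labd-8(17)-en-19-ol | C=C1CC[C@@H]2[C@](C)(CCC[C@]2(C)CO)[C@H]1CC[C@H](C)CCO[Si](C)(C)C(C)(C)C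
F5 | step 11 | (13S)-15-(tert-butyldimethylsilyloxy)labd-8(17)-en-19-al | C=C1CC[C@@H]2[C@](C)(CCC[C@]2(C)C=O)[C@H]1CC[C@H](C)CCO[Si](C)(C)C(C)(C)C
F6 | step 9 | (1S,5R,8S)-8-(2-hydroxyethyl)-1,5-dimethyl-6-oxabicyclo[3.2.1]octan-7-one | O=C1O[C@]2(C)CCC[C@@]1(C)[C@@H]2CCO
F7 | step 9 | (1S,5R,8S)-8-(2-iodoethyl)-1,5-dimethyl-6-oxabicyclo[3.2.1]octan-7-one | O=C1O[C@]2(C)CCC[C@@]1(C)[C@@H]2CCI
F8 | step 9 | alkylzinc iodide from F7 | O=C1O[C@]2(C)CCC[C@@]1(C)[C@@H]2CC[Zn]I
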